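**Retrosynthetic overview**
1. Side chain last: the C7 carbinol comes from chelate-controlled reduction of an α-aryloxy ketone, the C7–aryl bond from an aryllithium adding to an (R)-2-aryloxypropanoate, and the C8–O bond from Mitsunobu inversion of ethyl (S)-lactate on the pendant phenol.
2. The tetralin ring is the only ring made (all three benzene rings are bought). It is closed by oxidative dearomatization of the one free phenol of a mono-silylated (R,R)-dibenzylbutane to a p-quinone methide, which the second arene traps (sets C1).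
3. The two methyl stereocentres come from a double asymmetric hydrogenation of an achiral, centrosymmetric (1E,3E)-1,4-diaryl-2,3-dimethylbutadiene; the C2 symmetry of the product is then broken by mono-desilylation.
4. The diene comes from zirconocene homocoupling of an aryl propyne made from 4-bromo-2-methoxyphenol; the same aryl bromide supplies all three arenes.

Assumption: tetralin atoms are numbered C1 (aryl-bearing CH), C2, C3 (CHMe), C4 (CH2), with 6-OMe and 7-O, for description only; the SMILES are authoritative.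

**Step 1**
Reactants: 1, 4-bromo-2-methoxyphenol; 2, tert-butyldimethylsilyl chloride
Product: 3, (4-bromo-2-methoxyphenoxy)(tert-butyl)dimethylsilane
Conditions: TBSCl, imidazole, DMF, rt
Reagents that add atoms: tert-butyldimethylsilyl chloride, CC(C)(C)[Si](C)(C)Cl
Why: Standard phenol silylation; the aryl TBS ether survives the organometallic, hydrogenation, DDQ, Mitsunobu and hydride steps and is removed by fluoride.

**Step 2**
Reactants: 3; 4, prop-1-yn-1-ylmagnesium bromide
Product: 5, tert-butyl[2-methoxy-4-(prop-1-yn-1-yl)phenoxy]dimethylsilane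
Conditions: 4, ZnCl2, THF, 0 °C; then 3, Pd(PPh3)4 (3 mol%), 60 °C
Reagents that add atoms: prop-1-yn-1-ylmagnesium bromide, CC#C[Mg]Br
Why: Negishi alkynylation of an aryl bromide with an in situ alkynylzinc; no stereocentre.

**Step 3**
Reactants: 5 (2 equiv)
Product: 6, (1E,3E)-1,4-bis[4-(tert-butyldimethylsilyloxy)-3-methoxyphenyl]-2,3-dimethylbuta-1,3-diene
Conditions: Cp2ZrCl2 (0.55 equiv), n-BuLi (1.1 equiv), THF, −78 °C to rt; then 1 M HCl, 0 °C
Reagents that add atoms: none
Why: Negishi zirconocene alkyne homocoupling places both aryl groups α to Zr (2,5-diaryl-3,4-dimethylzirconacyclopentadiene), and protonolysis of the two C–Zr bonds with retention gives the (1E,3E)-diene.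

**Step 4**
Reactants: 6
Product: 7, (2R,3R)-1,4-bis[4-(tert-butyldimethylsilyloxy)-3-methoxyphenyl]-2,3-dimethylbutane
Conditions: H2 (50 bar), [Ir(cod)((S)-tBu-PHOX)]BArF (2 mol%), CH2Cl2, rt
Reagents that add atoms: none
Why: Proposed new method: each ArCH=C(Me)– half, twisted out of conjugation by the vicinal methyls, is an (E)-α-methylstilbene-type trisubstituted aryl alkene that Ir–P,N catalysts reduce by face-selective syn H2 delivery from an Ir(III) dihydride, so two catalyst-controlled reductions should give the homochiral (2R,3R) product (tetralin C2 and C3) with the minor enantiomer diverted into the meso isomer, which is removed as a diastereomer at compound 9. The closest known reactions are Ir-PHOX hydrogenation of unfunctionalized trisubstituted aryl alkenes and of 2,3-diarylbutadienes; the sense of induction is assigned by analogy with (E)-α-methylstilbene giving (R) and is checked by desilylating a sample to the known (8R,8′R)-dihydroguaiaretic acid, the (R)-ligand being used if it is opposite.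

**Step 5**
Reactants: 7
Product: 8, 4-[(2R,3R)-4-[4-(tert-butyldimethylsilyloxy)-3-methoxyphenyl]-2,3-dimethylbutyl]-2-methoxyphenol
Conditions: TBAF (1.0 equiv), THF, −20 to 0 °C; recovered 7 and diol (re-silylated) recycled
Reagents that add atoms: none
Why: Statistical mono-desilylation (at most about 50% per pass); because the two silyl ethers of C2-symmetric 7 are homotopic, only one mono-phenol can form.

**Step 6**
Reactants: 8
Product: 9, 4-[(1S,2S,3R)-7-(tert-butyldimethylsilyloxy)-6-methoxy-2,3-dimethyl-1,2,3,4-tetrahydronaphthalen-1-yl]-2-methoxyphenol (all-trans)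
Conditions: DDQ (1.0 equiv, slow addition), CH2Cl2–HFIP 4:1, 5 mM, −20 to 0 °C
Reagents that add atoms: none
Why: DDQ dehydrogenates the only free 4-alkyl-2-methoxyphenol to a p-quinone methide (oxidative dearomatization); HFIP-activated intramolecular 1,6-Friedel–Crafts attack by the silylated ring, para to its OMe, through a chair-like transition state with both methyls and the aryl equatorial, rearomatizes the phenol and sets C1 (S). Only the free-phenol ring can become the pendant ring, which fixes the regiochemistry.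

**Step 7**
Reactants: 9; 10, ethyl (S)-lactate
Product: 11, ethyl (2R)-2-{4-[(1S,2S,3R)-7-(tert-butyldimethylsilyloxy)-6-methoxy-2,3-dimethyl-1,2,3,4-tetrahydronaphthalen-1-yl]-2-methoxyphenoxy}propanoate
Conditions: PPh3, DIAD, THF, 0 °C to rt
Reagents that add atoms: ethyl (S)-lactate, CCOC(=O)[C@H](C)O
Why: Mitsunobu etherification of the only free phenol; SN2 inversion of the lactate carbinol sets C8 as R.

**Step 8**
Reactants: 11; 3 (as its aryllithium)
Product: 12, (2R)-1-[4-(tert-butyldimethylsilyloxy)-3-methoxyphenyl]-2-{4-[(1S,2S,3R)-7-(tert-butyldimethylsilyloxy)-6-methoxy-2,3-dimethyl-1,2,3,4-tetrahydronaphthalen-1-yl]-2-methoxyphenoxy}propan-1-one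
Conditions: MeNH(OMe)·HCl, i-PrMgCl, THF, −20 °C; then ArLi (from 3, n-BuLi, THF, −78 °C), −78 to 0 °C; NH4Cl
Reagents that add atoms: [4-(tert-butyldimethylsilyloxy)-3-methoxyphenyl]lithium, [Li]c1ccc(O[Si](C)(C)C(C)(C)C)c(OC)c1
Why: One-pot Weinreb amide formation and ketone synthesis; the stable N,O-chelated tetrahedral intermediate prevents over-addition, and the low temperature avoids epimerization at C8.

**Step 9**
Reactants: 12
Product: 13, (1S,2R)-1-[4-(tert-butyldimethylsilyloxy)-3-methoxyphenyl]-2-{4-[(1S,2S,3R)-7-(tert-butyldimethylsilyloxy)-6-methoxy-2,3-dimethyl-1,2,3,4-tetrahydronaphthalen-1-yl]-2-methoxyphenoxy}propan-1-ol (erythro)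
Conditions: Zn(BH4)2, Et2O, −30 to 0 °C
Reagents that add atoms: none
Why: Cram-chelate reduction; zinc bridges the ketone and α-aryloxy oxygens and hydride enters past the α-hydrogen, giving the anti (erythro) alcohol, so C7 is S next to C8 R.

**Step 10**
Reactants: 13
Product: 14, (1S,2R)-1-(4-hydroxy-3-methoxyphenyl)-2-{4-[(1S,2S,3R)-7-hydroxy-6-methoxy-2,3-dimethyl-1,2,3,4-tetrahydronaphthalen-1-yl]-2-methoxyphenoxy}propan-1-ol (CID53359464)
Conditions: TBAF (2.5 equiv), AcOH (2.5 equiv), THF, 0 °C to rt
Reagents that add atoms: none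
Why: Buffered fluoride desilylation of both aryl silyl ethers; no stereocentre is touched and the benzylic alcohol is stable under these conditions.

**Compound list**
1 | 4-bromo-2-methoxyphenol | COc1cc(Br)ccc1O | starting material
2 | tert-butyldimethylsilyl chloride | CC(C)(C)[Si](C)(C)Cl | starting material
3 | (4-bromo-2-methoxyphenoxy)(tert-butyl)dimethylsilane | COc1cc(Br)ccc1O[Si](C)(C)C(C)(C)C | intermediate
4 | prop-1-yn-1-ylmagnesium bromide | CC#C[Mg]Br | starting material
5 | tert-butyl[2-methoxy-4-(prop-1-yn-1-yl)phenoxy]dimethylsilane | CC#Cc1ccc(O[Si](C)(C)C(C)(C)C)c(OC)c1 | intermediate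
6 | (1E,3E)-1,4-bis[4-(TBSO)-3-methoxyphenyl]-2,3-dimethylbuta-1,3-diene | COc1cc(/C=C(C)/C(C)=C/c2ccc(O[Si](C)(C)C(C)(C)C)c(OC)c2)ccc1O[Si](C)(C)C(C)(C)C | intermediate
7 | (2R,3R)-1,4-bis[4-(TBSO)-3-methoxyphenyl]-2,3-dimethylbutane | COc1cc(C[C@@H](C)[C@H](C)Cc2ccc(O[Si](C)(C)C(C)(C)C)c(OC)c2)ccc1O[Si](C)(C)C(C)(C)C | intermediate
8 | 4-[(2R,3R)-4-[4-(TBSO)-3-methoxyphenyl]-2,3-dimethylbutyl]-2-methoxyphenol | COc1cc(C[C@@H](C)[C@H](C)Cc2ccc(O[Si](C)(C)C(C)(C)C)c(OC)c2)ccc1O | intermediate
9 | 4-[(1S,2S,3R)-7-(TBSO)-6-methoxy-2,3-dimethyl-1,2,3,4-tetrahydronaphthalen-1-yl]-2-methoxyphenol | COc1cc([C@H]2c3cc(O[Si](C)(C)C(C)(C)C)c(OC)cc3C[C@@H](C)[C@@H]2C)ccc1O | intermediate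
10 | ethyl (S)-lactate | CCOC(=O)[C@H](C)O | starting material
11 | ethyl (2R)-2-{4-[(1S,2S,3R)-7-(TBSO)-6-methoxy-2,3-dimethyltetralin-1-yl]-2-methoxyphenoxy}propanoate | CCOC(=O)[C@@H](C)Oc1ccc([C@H]2c3cc(O[Si](C)(C)C(C)(C)C)c(OC)cc3C[C@@H](C)[C@@H]2C)cc1OC | intermediate
12 | (2R)-1-[4-(TBSO)-3-methoxyphenyl]-2-{4-[(1S,2S,3R)-7-(TBSO)-6-methoxy-2,3-dimethyltetralin-1-yl]-2-methoxyphenoxy}propan-1-one | COc1cc(C(=O)[C@@H](C)Oc2ccc([C@H]3c4cc(O[Si](C)(C)C(C)(C)C)c(OC)cc4C[C@@H](C)[C@@H]3C)cc2OC)ccc1O[Si](C)(C)C(C)(C)C | intermediate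
13 | (1S,2R)-1-[4-(TBSO)-3-methoxyphenyl]-2-{4-[(1S,2S,3R)-7-(TBSO)-6-methoxy-2,3-dimethyltetralin-1-yl]-2-methoxyphenoxy}propan-1-ol | COc1cc([C@H](O)[C@@H](C)Oc2ccc([C@H]3c4cc(O[Si](C)(C)C(C)(C)C)c(OC)cc4C[C@@H](C)[C@@H]3C)cc2OC)ccc1O[Si](C)(C)C(C)(C)C | intermediate
14 | (1S,2R)-1-(4-hydroxy-3-methoxyphenyl)-2-{4-[(1S,2S,3R)-7-hydroxy-6-methoxy-2,3-dimethyltetralin-1-yl]-2-methoxyphenoxy}propan-1-ol | COc1cc([C@H](O)[C@@H](C)Oc2ccc([C@H]3c4cc(O)c(OC)cc4C[C@@H](C)[C@@H]3C)cc2OC)ccc1O | target

**Totals**
Total steps: 10. Longest linear sequence: 10 (from 1; compound 3 is reused in step 8).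

**Steps most likely to fail, with fallbacks**
- **Step 4** (incomplete second reduction, 1,4-reduction to the tetrasubstituted alkene, or poor ee and dl:meso ratio). Fallback: set the methyl stereocentres with an auxiliary instead. Oxidatively homocouple the enolate of commercial 4-benzyl-3-propionyl-oxazolidin-2-one (the enantiomer giving the (2S,3S)-2,3-dimethylsuccinyl bis-imide), reduce with LiBH4 to (2S,3S)-2,3-dimethylbutane-1,4-diol, make the ditosylate, and couple it under Cu catalysis with the Grignard reagent of 3 to reach 7.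
- **Step 6** (over-oxidation of 9 by DDQ, or quinone methide to styrene tautomerization eroding C2). Fallback: decouple oxidation from ring closure. Run DDQ in MeOH to isolate the benzylic methyl ether, then ionize it with BF3·OEt2 in CH2Cl2 at −78 °C so the Friedel–Crafts cyclization occurs with no oxidant present.
- **Step 3** (regioisomeric zirconacycles giving 1,3- or 2,4-diaryl dienes). Fallback: build the diene from a regiodefined alkenyl boronate. Cu-catalysed β-selective syn hydroboration of 5 (B2pin2, MeOH) gives (Z)-ArCH=C(Bpin)CH3, and Pd-catalysed oxidative homocoupling of this boronate gives 6.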